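**Retrosynthetic overview**
- The target comes from one-pot hydroxide removal of a phenol TBS ether and a methyl ester.
- The (2Z)-acrylate C=C is cut by a Still–Gennari olefination: a chromene aldehyde plus an α-(4-methylpent-3-enyl) phosphonoacetate.
- The aldehyde comes from the homoprenyl chromene by oxidation of the terminal E-methyl, bromination and a two-carbon aza-enolate alkylation.
- The pyran ring is the only ring formed (the benzene ring is bought). It is closed at the aryl C8a–O bond by a light-driven E→Z isomerization/dehydrogenative C–H etherification, so the tertiary C–O stereocentre of (S)-linalool becomes C2 unchanged.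
- The cyclization substrate comes from a Heck coupling of (S)-linalool with TBS-protected 3-bromo-5-methylphenol.

Assumption: (S)-(+)-linalool (coriandrol) is bought at ≥97% ee; the ee of the target equals that of this lot.
Assumption: the one-pot, two-stage irradiation in Step 3 is counted as one step.

**Step 1**
Reactants: 1, 3-bromo-5-methylphenol
Product: 2, (3-bromo-5-methylphenoxy)(tert-butyl)dimethylsilane
Conditions: TBSCl, imidazole, DMF, rt
Reagents that add atoms: TBSCl, CC(C)(C)[Si](C)(C)Cl
Why: Standard imidazole-promoted phenol silylation; the silyl ether keeps the arene electron-rich for Step 3 and is removed by hydroxide in Step 9.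

**Step 2**
Reactants: 2, aryl bromide; 3, (S)-(+)-linalool (1.5 equiv)
Product: 4, (1E,3S)-1-[3-(tert-butyldimethylsilyloxy)-5-methylphenyl]-3,7-dimethylocta-1,6-dien-3-ol
Conditions: Pd2(dba)3 (2.5 mol%), [HP(t-Bu)3]BF4 (6 mol%), Cy2NMe, dioxane, 70 °C
Reagents that add atoms: none (both coupling partners are listed reactants)
Why: Mizoroki–Heck coupling: aryl-Pd adds to the terminal vinyl carbon and syn β-H elimination can only give the E-styrene (the carbinol carbon has no H), the trisubstituted alkene is inert, and the C3 stereocentre is not touched.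

**Step 3**
Reactants: 4, E-styrenyl tertiary alcohol
Product: 6, tert-butyldimethyl{[(2S)-2,8-dimethyl-2-(4-methylpent-3-en-1-yl)-2H-chromen-6-yl]oxy}silane, formed via 5, the (1Z,3S)-isomer of 4 (generated in situ, not isolated)
Conditions: fac-Ir(ppy)3 (1 mol%), degassed MeCN (0.02 M), 450 nm LEDs, rt, ~2 h; then add 9-mesityl-3,6-di-tert-butyl-10-phenylacridinium BF4 (5 mol%), Co(dmgH)2(py)Cl (5 mol%), 2,6-lutidine (0.2 equiv), 450 nm, rt, Ar (H2 evolved)
Reagents that add atoms: none
Why: Proposed new method: a one-pot E→Z isomerization/acceptorless dehydrogenative C(sp2)–H etherification — triplet energy transfer from Ir(ppy)3 converts 4 into the twisted, no-longer-sensitized Z-isomer 5, whose tertiary OH sits over the ring; the excited acridinium then oxidizes the silyloxyarene to its radical cation, the hydroxyl oxygen attacks the ring carbon para to OTBS (highest positive charge, six-membered closure, the other ortho site is shielded by OTBS), and after proton loss the cyclohexadienyl radical is dehydrogenated by the cobaloxime, closing the pyran ring without making or breaking any bond at the carbinol carbon, so the (S) centre from linalool is retained; the closest known reaction types are the photocatalytic E→Z isomerization/oxidative cyclization of cinnamic acids to coumarins and acridinium/cobaloxime dehydrogenative arene C–H amination and lactonization, none of which uses a tertiary aliphatic alcohol to build a 2H-chromene.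

**Step 4**
Reactants: 6, homoprenyl chromene
Product: 7, (2E)-5-[(2S)-6-(tert-butyldimethylsilyloxy)-2,8-dimethyl-2H-chromen-2-yl]-2-methylpent-2-en-1-ol
Conditions: SeO2 (0.3 equiv), t-BuOOH, salicylic acid (cat.), CH2Cl2, 0 °C→rt; then NaBH4, MeOH, 0 °C
Reagents that add atoms: selenium dioxide, O=[Se]=O, with tert-butyl hydroperoxide, CC(C)(C)OO, as terminal oxidant (source of the new O)
Why: Catalytic SeO2 allylic oxidation (ene, then [2,3]-sigmatropic shift) oxidizes the E-methyl of a gem-dimethyl trisubstituted alkene to the (E)-allylic alcohol, the borohydride quench returns any over-oxidized enal, and the ring alkene has no allylic C–H because C2 is quaternary.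

**Step 5**
Reactants: 7, allylic alcohol
Product: 8, (2S)-2-[(3E)-5-bromo-4-methylpent-3-en-1-yl]-6-(tert-butyldimethylsilyloxy)-2,8-dimethyl-2H-chromene (used crude)
Conditions: CBr4, PPh3, CH2Cl2, 0 °C
Reagents that add atoms: carbon tetrabromide, BrC(Br)(Br)Br
Why: Appel bromination of a primary allylic alcohol under neutral conditions at 0 °C gives the bromide without allylic transposition or loss of E geometry.

**Step 6**
Reactants: 8, allylic bromide; 9, acetaldehyde N-tert-butylimine (1.5 equiv)
Product: 10, (4E)-7-[(2S)-6-(tert-butyldimethylsilyloxy)-2,8-dimethyl-2H-chromen-2-yl]-4-methylhept-4-enal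
Conditions: 9, LDA, THF, −78→0 °C; then 8, −78→0 °C; then aq. oxalic acid (pH ~4), rt
Reagents that add atoms: acetaldehyde N-tert-butylimine, CC=NC(C)(C)C (the CH2–CH= unit); water, O (aldehyde oxygen on hydrolysis)
Why: Metalated-imine (aza-enolate) alkylation is an SN2 reaction at the primary allylic bromide that keeps the alkene geometry, and mild acid hydrolysis of the imine releases the two-carbon-homologated aldehyde directly.

**Step 7**
Reactants: 11, methyl bis(2,2,2-trifluoroethyl)phosphonoacetate; 12, 5-bromo-2-methylpent-2-ene
Product: 13, methyl 2-[bis(2,2,2-trifluoroethoxy)phosphoryl]-6-methylhept-5-enoate (racemic; this centre becomes sp2 in Step 8)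
Conditions: NaH, DMF, 0 °C; then 12, NaI (cat.), 50 °C
Reagents that add atoms: none (all new atoms come from the listed reactants)
Why: C-alkylation of the stabilized phosphonoacetate anion with a primary bromide (iodide-assisted SN2), with excess 11 used to limit dialkylation.

**Step 8**
Reactants: 10, aldehyde; 13, phosphonate (1.3 equiv)
Product: 14, methyl (2Z,6E)-9-[(2S)-6-(tert-butyldimethylsilyloxy)-2,8-dimethyl-2H-chromen-2-yl]-6-methyl-2-(4-methylpent-3-en-1-yl)nona-2,6-dienoate
Conditions: 13, KHMDS, 18-crown-6, THF, −78 °C; then 10, −78 °C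
Reagents that add atoms: none (all new atoms come from the listed reactants)
Why: Still–Gennari olefination: the electron-poor bis(trifluoroethyl) phosphonate with a crown-sequestered potassium ion eliminates quickly from the kinetic adduct, placing the ester cis to the aldehyde-derived chain (2Z).

**Step 9**
Reactants: 14, TBS ether methyl ester
Product: 15, (S)-sargachromenol, (2Z,6E)-9-[(2S)-6-hydroxy-2,8-dimethyl-2H-chromen-2-yl]-6-methyl-2-(4-methylpent-3-en-1-yl)nona-2,6-dienoic acid
Conditions: LiOH·H2O (10 equiv), degassed THF/MeOH/H2O (3:1:1), 45 °C, Ar; then aq. citric acid to pH 4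
Reagents that add atoms: lithium hydroxide/water, [Li+].[OH-] / O (one carboxyl oxygen)
Why: One-pot saponification of the methyl ester and hydroxide cleavage of the aryl silyl ether; these conditions do not ionize the C2–O bond or isomerize the Z-enoate, and degassing protects the chromenol from air oxidation.

**Compound list**
1 | 3-bromo-5-methylphenol | Cc1cc(O)cc(Br)c1 | starting material
2 | (3-bromo-5-methylphenoxy)(tert-butyl)dimethylsilane | Cc1cc(Br)cc(O[Si](C)(C)C(C)(C)C)c1 | intermediate
3 | (S)-(+)-linalool | CC(C)=CCC[C@](C)(O)C=C | starting material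
4 | (1E,3S)-1-[3-(TBSO)-5-methylphenyl]-3,7-dimethylocta-1,6-dien-3-ol | CC(C)=CCC[C@](C)(O)/C=C/c1cc(C)cc(O[Si](C)(C)C(C)(C)C)c1 | intermediate
5 | (1Z,3S)-1-[3-(TBSO)-5-methylphenyl]-3,7-dimethylocta-1,6-dien-3-ol | CC(C)=CCC[C@](C)(O)/C=C\c1cc(C)cc(O[Si](C)(C)C(C)(C)C)c1 | intermediate (in situ, not isolated)
6 | tert-butyldimethyl{[(2S)-2,8-dimethyl-2-(4-methylpent-3-en-1-yl)-2H-chromen-6-yl]oxy}silane | CC(C)=CCC[C@@]1(C)C=Cc2cc(O[Si](C)(C)C(C)(C)C)cc(C)c2O1 | intermediate
7 | (2E)-5-[(2S)-6-(TBSO)-2,8-dimethyl-2H-chromen-2-yl]-2-methylpent-2-en-1-ol | OC/C(C)=C/CC[C@@]1(C)C=Cc2cc(O[Si](C)(C)C(C)(C)C)cc(C)c2O1 | intermediate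
8 | (2S)-2-[(3E)-5-bromo-4-methylpent-3-en-1-yl]-6-(TBSO)-2,8-dimethyl-2H-chromene | BrC/C(C)=C/CC[C@@]1(C)C=Cc2cc(O[Si](C)(C)C(C)(C)C)cc(C)c2O1 | intermediate
9 | acetaldehyde N-tert-butylimine | CC=NC(C)(C)C | starting material
10 | (4E)-7-[(2S)-6-(TBSO)-2,8-dimethyl-2H-chromen-2-yl]-4-methylhept-4-enal | O=CCC/C(C)=C/CC[C@@]1(C)C=Cc2cc(O[Si](C)(C)C(C)(C)C)cc(C)c2O1 | intermediate
11 | methyl bis(2,2,2-trifluoroethyl)phosphonoacetate | COC(=O)CP(=O)(OCC(F)(F)F)OCC(F)(F)F | starting material
12 | 5-bromo-2-methylpent-2-ene | CC(C)=CCCBr | starting material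
13 | methyl 2-[bis(2,2,2-trifluoroethoxy)phosphoryl]-6-methylhept-5-enoate (racemic) | COC(=O)C(CCC=C(C)C)P(=O)(OCC(F)(F)F)OCC(F)(F)F | intermediate
14 | methyl (2Z,6E)-9-[(2S)-6-(TBSO)-2,8-dimethyl-2H-chromen-2-yl]-6-methyl-2-(4-methylpent-3-en-1-yl)nona-2,6-dienoate | CC(C)=CCC/C(=C/CC/C(C)=C/CC[C@@]1(C)C=Cc2cc(O[Si](C)(C)C(C)(C)C)cc(C)c2O1)C(=O)OC | intermediate
15 | (S)-sargachromenol | CC(C)=CCC/C(=C/CC/C(C)=C/CC[C@@]1(C)C=Cc2cc(O)cc(C)c2O1)C(=O)O | target

**Totals**
Total steps: 9. Longest linear sequence: 8 (Steps 1–6, 8, 9); Step 7 is the single-step side branch.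

**Three steps most likely to fail**
1. Step 3 (proposed new photocascade).
   - Risks: triplet [2+2] of the styrene with the tethered prenyl alkene during isomerization; oxidation of the trisubstituted alkene or of the more easily oxidized chromene product; acid-promoted ionization of the tertiary allylic alcohol.
   - Fallback (known chemistry, +2 steps): put a halogen at the future C8a instead of using C–H. Para-brominate 3-iodo-5-methylphenol (NBS), protect with TBSCl, and run the Heck coupling with (S)-linalool selectively at C–I. Then isomerize E→Z with Ir(ppy)3 and close the ring by Pd-catalysed intramolecular C–O coupling of the tertiary alcohol with the aryl bromide (Pd(OAc)2, bulky biaryl phosphine, Cs2CO3, toluene) to give the same chromene 6.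
2. Step 4 (SeO2 oxidation in the presence of the electron-rich chromene).
   - Risks: modest yield or ring oxidation.
   - Fallback: oxidize before building the ring. Apply SeO2/t-BuOOH to (S)-linalool itself to give (S,E)-8-hydroxylinalool, protect the primary OH as its acetate, carry it through the Heck coupling and photocyclization, and release alcohol 7 with DIBAL at −78 °C.
3. Step 8 (Still–Gennari olefination with an α-alkylated phosphonate).
   - Risks: insufficient Z:E ratio or an inseparable E isomer.
   - Fallback: set the geometry by syn addition to an alkyne. Alkylate bromide 8 with lithiated 1-(trimethylsilyl)propyne, then treat with MeLi and ClCO2Me to give the 2-ynoate. Pd(PPh3)4/Bu3SnH syn-hydrostannation puts tin at C2; iododestannylation and Negishi coupling with 4-methylpent-3-enylzinc bromide then give 14 with the ester cis to the chain.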